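**Retrosynthetic overview**
1. The two methyl groups are treated as the carbon ends of an excised sulfur bridge: target ⇒ sulfolane-fused 1-aryl-1,2-dihydronaphthalene (C–S → C–H in the last step).
2. Key disconnection, C2–C3 and C1–C8a together ⇒ achiral (E)-cinnamyl 3-arylpropargyl sulfone. An enantioselective gold-catalysed formal [4+2] closes the sulfolane ring and ring B in one operation and sets C1 and C2. The arylalkyne is the four-carbon partner and the styrene the two-carbon partner.
3. Enyne sulfone ⇒ S-oxidation of the sulfide ⇒ Sonogashira coupling of 4-iodoveratrole with a cinnamyl propargyl sulfide.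
4. That sulfide ⇒ veratraldehyde, vinylmagnesium bromide, thiourea and propargyl bromide.
5. Ring order: both veratryl rings are bought, the sulfolane ring and ring B form simultaneously, and the sulfur ring is deleted at the end.

The facial sense of the digold catalyst on this new substrate cannot be predicted, so the enantiomer of DTBM-MeO-BIPHEP [(6,6'-dimethoxybiphenyl-2,2'-diyl)bis[bis(3,5-di-tert-butyl-4-methoxyphenyl)phosphine]] that leads to 12 is assigned from the crystalline product of a test reaction (anomalous-dispersion X-ray on sulfur), both ligand enantiomers being equally available.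

**Step 1**
Reactants: 1 3,4-dimethoxybenzaldehyde (veratraldehyde); 2 vinylmagnesium bromide
Product: 3 (±)-1-(3,4-dimethoxyphenyl)prop-2-en-1-ol
Conditions: THF, 0 °C to rt; H2O quench
Reagents that add atoms: none
Why: Grignard 1,2-addition to an aromatic aldehyde, in which the carbinol centre may be racemic because step 2 erases it.

**Step 2**
Reactants: 3 (±)-1-(3,4-dimethoxyphenyl)prop-2-en-1-ol; 4 thiourea; 5 propargyl bromide
Product: 8 (E)-1,2-dimethoxy-4-[3-(prop-2-yn-1-ylsulfanyl)prop-1-en-1-yl]benzene, via isothiouronium chloride 6 (not isolated), via sodium thiolate 7 (not isolated)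
Conditions: 4, aq HCl (1.2 equiv), EtOH, 0 °C to rt; degassed aq NaOH (2.2 equiv), 50 °C, N2; then 5, 0 °C to rt
Reagents that add atoms: none
Why: Acid ionises the activated alcohol to the 3,4-dimethoxycinnamyl cation, which the soft sulfur of thiourea captures at the open terminus (SN1' allylic transposition giving the conjugated (E)-styrene), and alkaline isothiouronium hydrolysis releases the thiolate for SN2 S-alkylation (isothiouronium route to thioethers) without handling a free thiol.

**Step 3**
Reactants: 8 (E)-cinnamyl-type propargyl sulfide; 9 4-iodo-1,2-dimethoxybenzene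
Product: 10 (E)-3-(3,4-dimethoxyphenyl)prop-2-en-1-yl 3-(3,4-dimethoxyphenyl)prop-2-yn-1-yl sulfide
Conditions: PdCl2(PPh3)2 (2 mol%), CuI (4 mol%), Et3N, THF, rt
Reagents that add atoms: none
Why: Sonogashira coupling of a terminal alkyne with an aryl iodide runs at rt, where the dialkyl sulfide and the styrene are spectators and the amine is too weak a base to isomerise the propargyl sulfide to an allene.

**Step 4**
Reactants: 10 enyne sulfide
Product: 11 (E)-3-(3,4-dimethoxyphenyl)prop-2-en-1-yl 3-(3,4-dimethoxyphenyl)prop-2-yn-1-yl sulfone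
Conditions: 30% H2O2 (3 equiv), (NH4)6Mo7O24·4H2O (5 mol%), EtOH, 0 °C to rt; recrystallise
Reagents that add atoms: hydrogen peroxide, OO
Why: Molybdate-catalysed peroxide S-oxidation (sulfide to sulfoxide to sulfone) is much faster than attack on the styrene or the alkyne, and it follows step 3 because a terminal propargyl sulfone would isomerise to the allenyl sulfone under the amine base.

**Step 5 (key step)**
Reactants: 11 enyne sulfone
Product: 12 (3aS,4R)-4-(3,4-dimethoxyphenyl)-6,7-dimethoxy-1,3,3a,4-tetrahydronaphtho[2,3-c]thiophene 2,2-dioxide (H-3a and H-4 trans)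
Conditions: [DTBM-MeO-BIPHEP](AuCl)2 (3 mol%, enantiomer chosen for the 3aS,4R configuration of 12), AgSbF6 (6 mol%), 4 Å MS, CH2Cl2, 0 °C to rt; recrystallise to raise ee
Reagents that add atoms: none
Why: Proposed new method: cationic monovalent gold binds the alkyne, the electron-rich (E)-styrene attacks the propargylic alkyne carbon anti to gold (5-exo-dig, closing the sulfolane ring and placing charge on the 3,4-dimethoxybenzylic carbon), and the alkyne-borne veratryl ring, held cis to that carbon, closes ring B by Friedel–Crafts attack para to its 3-methoxy group before protodeauration, so the (E)-geometry is copied into the trans C3a/C4 relationship and the chiral digold pocket selects the alkene face and hence the absolute (3aS,4R) configuration; the closest known reaction types are the gold-catalysed formal [4+2] (dehydro-Diels–Alder type) cycloaddition of aryl-alkyne 1,6-enynes and the enantioselective enyne hydroarylation/cyclisation run on cinnamyl-type enynes using the same digold complexes, the untested element being the SO2 link, chosen because it has no lone pair to bind gold or to assist the competing 6-endo hydride-shift path.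

**Step 6**
Reactants: 12 tricyclic sulfone
Product: 14 (1R,2S)-1-(3,4-dimethoxyphenyl)-6,7-dimethoxy-2,3-dimethyl-1,2-dihydronaphthalene (target), via tricyclic thiolane 13 (not isolated)
Conditions: LiAlH4 (4 equiv), THF, reflux; 0 °C, EtOAc then EtOH quench; then Raney Ni (W-2, deactivated by reflux in acetone), EtOH–THF, 0 °C to rt
Reagents that add atoms: none
Why: Five-membered cyclic sulfones are reduced to sulfides by LiAlH4, and Raney nickel desulfurisation (Mozingo-type C–S hydrogenolysis) then turns both ring CH2–S groups into the C2 and C3 methyl groups without touching either stereocentre, while acetone-deactivated nickel at or below rt spares the trisubstituted styrene.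

**Compound list**
1 | 3,4-dimethoxybenzaldehyde | COc1ccc(C=O)cc1OC | starting material
2 | vinylmagnesium bromide | C=C[Mg]Br | starting material
3 | (±)-1-(3,4-dimethoxyphenyl)prop-2-en-1-ol | COc1ccc(C(O)C=C)cc1OC | intermediate
4 | thiourea | NC(N)=S | starting material
5 | propargyl bromide | C#CCBr | starting material
6 | S-[(E)-3-(3,4-dimethoxyphenyl)prop-2-en-1-yl]isothiouronium chloride | COc1ccc(/C=C/CSC(N)=[NH2+])cc1OC.[Cl-] | intermediate
7 | sodium (E)-3-(3,4-dimethoxyphenyl)prop-2-ene-1-thiolate | COc1ccc(/C=C/C[S-])cc1OC.[Na+] | intermediate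
8 | (E)-1,2-dimethoxy-4-[3-(prop-2-yn-1-ylsulfanyl)prop-1-en-1-yl]benzene | COc1ccc(/C=C/CSCC#C)cc1OC | intermediate
9 | 4-iodo-1,2-dimethoxybenzene | COc1ccc(I)cc1OC | starting material
10 | (E)-3-(3,4-dimethoxyphenyl)prop-2-en-1-yl 3-(3,4-dimethoxyphenyl)prop-2-yn-1-yl sulfide | COc1ccc(/C=C/CSCC#Cc2ccc(OC)c(OC)c2)cc1OC | intermediate
11 | (E)-3-(3,4-dimethoxyphenyl)prop-2-en-1-yl 3-(3,4-dimethoxyphenyl)prop-2-yn-1-yl sulfone | COc1ccc(/C=C/CS(=O)(=O)CC#Cc2ccc(OC)c(OC)c2)cc1OC | intermediate
12 | (3aS,4R)-4-(3,4-dimethoxyphenyl)-6,7-dimethoxy-1,3,3a,4-tetrahydronaphtho[2,3-c]thiophene 2,2-dioxide | COc1ccc([C@@H]2c3cc(OC)c(OC)cc3C=C4CS(=O)(=O)C[C@H]42)cc1OC | intermediate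
13 | (3aS,4R)-4-(3,4-dimethoxyphenyl)-6,7-dimethoxy-1,3,3a,4-tetrahydronaphtho[2,3-c]thiophene | COc1ccc([C@@H]2c3cc(OC)c(OC)cc3C=C4CSC[C@H]42)cc1OC | intermediate
14 | (1R,2S)-1-(3,4-dimethoxyphenyl)-6,7-dimethoxy-2,3-dimethyl-1,2-dihydronaphthalene | COc1ccc([C@@H]2c3cc(OC)c(OC)cc3C=C(C)[C@H]2C)cc1OC | target

**Total step count:** 6. **Longest linear sequence:** 6 (1 → 3 → 8 → 10 → 11 → 12 → 14).

**Steps most likely to fail**

**Step 5.** Possible failures:
- 6-endo cyclisation to a cyclopropane-fused thiopyran dioxide.
- A sluggish reaction, because the tether withdraws electron density.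
- Modest ee.

The fallback sets out from 11 and comes back at 12.
- Heating 11 with Et3N in toluene isomerises the propargyl sulfone to the allenyl sulfone F1.
- The aryl-allene unit of F1 then acts as the diene in a thermal intramolecular Diels–Alder reaction with the (E)-styrene (a Garratt–Braverman-related ene–allene cyclisation).
- This again closes both rings at once. Because the addition is suprafacial, it again gives only the trans C3a/C4 relationship.
- Base-mediated proton shift rearomatises the adduct to the racemate of 12 and the mirror-image sulfone F2.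
- Preparative chromatography on a chiral stationary phase removes F2 and delivers 12.

**Step 6.** Possible failures:
- Saturation of the C3=C4 styrene on nickel.
- Migration of that alkene on nickel.

The fallback sets out from 12 and comes back at 14. It masks the alkene before any nickel is used.
- Hydroboration–oxidation (BH3·THF; H2O2, NaOH) gives the benzylic alcohol F3. The sulfur is already fully oxidised, so the peroxide work-up does not affect it. The new centres at C9 and C9a are inconsequential.
- LiAlH4 gives the hydroxy thiolane F4.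
- Raney Ni at rt gives the hydroxy tetralin F5.
- Catalytic TsOH·H2O in toluene ionises the p-methoxy-stabilised benzylic alcohol and removes the C3 proton (E1), which regenerates only the conjugated C3=C4 alkene of 14.
- C1 and C2 are never touched.

**Step 3.** Possible failures:
- Sulfur slows palladium or copper.
- The propargyl sulfide isomerises.

The fallback sets out from 9 and thiolate 7 and comes back at 10, so palladium never meets sulfur.
- Compound 9 is coupled with propargyl alcohol (PdCl2(PPh3)2, CuI, Et3N) to give the arylpropargyl alcohol F6.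
- An Appel reaction (CBr4, PPh3, CH2Cl2, 0 °C) gives the arylpropargyl bromide F7.
- F7 replaces propargyl bromide in the alkylation of thiolate 7, generated as in step 2, and gives 10 directly.

**Further compounds**
F1 | step 5 | (E)-3-(3,4-dimethoxyphenyl)prop-2-en-1-yl 3-(3,4-dimethoxyphenyl)propa-1,2-dien-1-yl sulfone | COc1ccc(/C=C/CS(=O)(=O)C=C=Cc2ccc(OC)c(OC)c2)cc1OC
F2 | step 5 | (3aR,4S)-4-(3,4-dimethoxyphenyl)-6,7-dimethoxy-1,3,3a,4-tetrahydronaphtho[2,3-c]thiophene 2,2-dioxide | COc1ccc([C@H]2c3cc(OC)c(OC)cc3C=C4CS(=O)(=O)C[C@@H]42)cc1OC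
F3 | step 6 | (3aS,4R)-4-(3,4-dimethoxyphenyl)-9-hydroxy-6,7-dimethoxy-1,3,3a,4,9,9a-hexahydronaphtho[2,3-c]thiophene 2,2-dioxide | COc1ccc([C@@H]2c3cc(OC)c(OC)cc3C(O)C4CS(=O)(=O)C[C@H]42)cc1OC
F4 | step 6 | (3aS,4R)-4-(3,4-dimethoxyphenyl)-6,7-dimethoxy-1,3,3a,4,9,9a-hexahydronaphtho[2,3-c]thiophen-9-ol | COc1ccc([C@@H]2c3cc(OC)c(OC)cc3C(O)C4CSC[C@H]42)cc1OC
F5 | step 6 | (3S,4R)-4-(3,4-dimethoxyphenyl)-6,7-dimethoxy-2,3-dimethyl-1,2,3,4-tetrahydronaphthalen-1-ol | COc1ccc([C@@H]2c3cc(OC)c(OC)cc3C(O)C(C)[C@H]2C)cc1OC
F6 | step 3 | 3-(3,4-dimethoxyphenyl)prop-2-yn-1-ol | COc1ccc(C#CCO)cc1OC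
F7 | step 3 | 4-(3-bromoprop-1-yn-1-yl)-1,2-dimethoxybenzene | COc1ccc(C#CCBr)cc1OC
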